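The earlier runs and the new flask stem from a simulated flask for substances that don't exist.

I decided to count turnovers: for each substrate turned into side product, how many turned into target?

| setting | Wednesday's | Saturday's | Tuesday's | blue | red | teal |
|---|---|---|---|---|---|---|
| substrate | 20 mM | 20 mM | 40 mM | 20 mM | 20 mM | 20 mM |
| reagent | 20 mM | 30 mM | 40 mM | 40.0 mM | 40.0 mM | 40.0 mM |
| temperature | 25 °C | 36 °C | 25 °C |  | 40 °C | 20 °C |
| remark | run made earlier | run made earlier | run made earlier | at 20 °C until 30 min, from then on at 40 °C |  |  |
| time |  |  |  | 2.5 h | 2.5 h | 2.5 h |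

- Wednesday's (time / h: target / %, side product / %): 0.500: 26.5, 9.4; 0.833: 33.5, 12.3; 2.00: 41.6, 16.5; 3.00: 44.5, 17.9; 6.00: 48.1, 19.8
- Saturday's (time / h: target / %, side product / %): 0.250: 33.8, 14.3; 0.417: 39.9, 17.9; 0.833: 45.5, 20.7; 1.50: 49.6, 23.1; 3.00: 53.8, 25.5
- Tuesday's (time / h: target / %, side product / %): 0.500: 37.4, 7.1; 2.00: 47.9, 9.8; 3.00: 49.9, 10.8; 4.00: 51.7, 10.9; 6.00: 53.1, 11.5

(readings scatter by 0.3 percentage points)

1. the flask with the highest share of target in all that became target or side product ("all alike" if they lie within 1.5 percentage points) (blue / red / teal / all alike)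
2. share of target in all that became target or side product, blue
3. share of target in all that became target or side product, red
4. share of target in all that became target or side product, teal

- a reading or a percentage of target counts all its forms, free or not

I reckoned down a ladder, fastest rung first.

1. First readings: Saturday's run had turned 48.1% of its substrate after 0.250 h, and Wednesday's run 35.9% after 0.500 h. I read the target to side product ratio there.

2. Reagent drifts more slowly: at that reading of Saturday's run, one reagent per target had used 22.5% of its charge. Taking one reagent per target, Wednesday's ratio 2.82 stood at mean c(reagent) 17.4 mM, and Tuesday's 5.27 at 32.5 mM. Dividing gave 0.162 mM⁻¹ and 0.162 mM⁻¹. This is s, target formed per side product per mM of reagent, a selectivity factor.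

3. Temperature: Saturday's run gave 0.0888 mM⁻¹, lower. Carrying ln s straight through these two readings, I got 0.214 mM⁻¹ at 20 °C and 0.0713 mM⁻¹ at 40 °C.

4. The tail crawls: Wednesday's target rose 3.6 percentage points from 3.00 h to 6.00 h. I took the share as s·c/(1 + s·c), with c the mean c(reagent). For teal I borrowed Tuesday's target at 2.00 h, giving c(reagent) 35.2 mM and 88.3%. For red I borrowed Saturday's last target, giving 34.6 mM and 71.2%. For blue I took Wednesday's first sum as turned cold and Saturday's last sum as the total, giving 78.9%. Teal led my reckoning.

The forecast named teal, with 77% for blue, 70% for red and 88% for teal, on the ground that “Side product is therefore favoured by heat”, and it stood slightly below me on blue and red.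

The flasks gave teal the lead: blue 78.1%, red 70.5%, teal 88.3%.

    substrate + reagent → target (k = 0.0405 L mol⁻¹ s⁻¹, Ea = 56.0 kJ mol⁻¹)
    substrate → side product (k = 5.71 × 10⁻⁴ s⁻¹, Ea = 99.0 kJ mol⁻¹)
    substrate + target ⇌ idle adduct, settled at all times (K = 2310 L mol⁻¹, ΔH = −39.0 kJ mol⁻¹)
    (constants at 40 °C)

Red ended with reagent at 70% of its charge, a mean c(reagent) of 34.0 mM, and the share from s then came to 70.8%. Teal at 2.50 h held idle adduct at 79.1%, counted as two, beside target at 51.0%, all its forms counted. The neighbour was red with 160 mM of reagent, 8.00 equiv. Its reagent ended at 89% of its charge, a mean of 151 mM, so the share from s at 40 °C came to 91.5%. That flask gave 91.5%, with side product at 8.05%.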